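**Retrosynthetic overview**
- Ferugin ⇒ O-acetylferutinin: the last bond made is C9–O, by a dehydrogenative anti-Markovnikov hydroxylation of the C8=C9 alkene with water (the alkene moves to C8=C14), followed by phenol deacetylation.
- O-Acetylferutinin ⇒ jaeschkeanadiol + 4-acetoxybenzoyl chloride (C6–O acylation).
- Jaeschkeanadiol ⇒ cyclopentane triene diol by ring-closing metathesis (C8=C9). The five-membered ring is present from the first step; the seven-membered ring is formed second.
- Triene diol ⇒ isopropyl addition to the C4 ketone ⇐ anti aldol (C5–C6) of a regiodefined cyclopentanone enolate with 3-methylbut-3-enal.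
- Enolate ⇒ copper-catalysed asymmetric conjugate methylation of 3-allylcyclopent-2-enone (quaternary C1) ⇐ 3-ethoxycyclopent-2-enone + allylmagnesium bromide.

Labels: C1–C15 are daucane labels, used in the text for all compounds. C1 is the quaternary ring-fusion carbon (methyl C15); C2, C3; C4 is the carbinol carbon bearing isopropyl; C5 is the ring-fusion CH; C6 is the ester carbon; C7; C8 (bearing C14); C9; C10. The target is 1β-methyl, 4β-OH, 5α-H, 6α-acyloxy, 9α-OH, i.e. (1R,4R,5S,6S,9S).

Step 2 is written for the enantiomer of the carbene ligand that gives the (R) quaternary centre. The ligand is the carbene from 2-[trans-3-(2,6-diethylphenyl)-4,5-diphenyl-4,5-dihydro-1H-imidazol-3-ium-1-yl]benzenesulfonate, used as its silver complex [Ag(C31H29N2O3S)]2 made with Ag2O.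

Co(dmgH)2pyCl is chloro(pyridine)bis(dimethylglyoximato)cobalt, C13H19ClCoN5O4.

**Route**

Step 1
Reactants: 1 3-ethoxycyclopent-2-en-1-one; 2 allylmagnesium bromide
Product: 4 3-(prop-2-en-1-yl)cyclopent-2-en-1-one, via bromomagnesium alkoxide 3 (not isolated)
Conditions: 2 (1.2 equiv), THF, 0 °C; then 1 M aq. HCl, 0 °C, 20 min
Reagents that add atoms: allylmagnesium bromide (2), C=CC[Mg]Br; water, O
Why: Grignard 1,2-addition to the vinylogous ester, then acid hydrolysis of the enol ether with loss of water (Stork–Danheiser 1,3-carbonyl transposition) gives the β-allyl enone; no stereocentre is formed.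

Step 2
Reactants: 4 3-(prop-2-en-1-yl)cyclopent-2-en-1-one; 5 trimethylaluminium
Product: 7 triethyl{[(3R)-3-methyl-3-(prop-2-en-1-yl)cyclopent-1-en-1-yl]oxy}silane, via dimethylaluminium enolate 6 (not isolated)
Conditions: 5 (2.0 equiv), Cu(OTf)2 (5 mol %), [Ag(C31H29N2O3S)]2 (2.5 mol %, one enantiomer), THF, −78 °C, 24 h; then Et3SiOTf (2.5 equiv), −78 → 0 °C; aq. NaHCO3
Reagents that add atoms: trimethylaluminium (5), C[Al](C)C; triethylsilyl trifluoromethanesulfonate, CC[Si](CC)(CC)OS(=O)(=O)C(F)(F)F
Why: Copper-catalysed asymmetric conjugate addition of an alkylaluminium to a β-substituted cyclopentenone: the chiral sulfonate-bearing carbene–copper complex delivers methyl to one enantiotopic face of the β-carbon and so sets the quaternary C1 as R, and O-silylation of the aluminium enolate stores the enolate on the C5 side.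

Step 3
Reactants: 8 3-methylbut-3-en-1-ol
Product: 9 3-methylbut-3-enal
Conditions: Dess–Martin periodinane (1.1 equiv), NaHCO3 (3 equiv), CH2Cl2, 0 °C, 1 h; filtered through basic alumina, used at once as a cold CH2Cl2 solution
Reagents that add atoms: none
Why: Dess–Martin oxidation is fast and non-basic, so the β,γ-unsaturated aldehyde forms without migration of the alkene into conjugation; no stereocentre is formed.

Step 4
Reactants: 7 triethyl{[(3R)-3-methyl-3-(prop-2-en-1-yl)cyclopent-1-en-1-yl]oxy}silane; 9 3-methylbut-3-enal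
Product: 12 (2S,3R)-2-[(1S)-1-hydroxy-3-methylbut-3-en-1-yl]-3-methyl-3-(prop-2-en-1-yl)cyclopentan-1-one, via lithium enolate 10 (not isolated), via dicyclohexylboron enolate 11 (not isolated)
Conditions: MeLi (1.05 equiv), THF, 0 °C, 1 h; (c-C6H11)2BCl (1.2 equiv), −78 °C, 30 min; 9 (1.5 equiv), −78 → −20 °C, 3 h; then pH 7 buffer, MeOH, 30% H2O2, 0 °C
Reagents that add atoms: 3-methylbut-3-enal (9), C=C(C)CC=O
Why: Boron-mediated aldol addition through a Zimmerman–Traxler chair: the ring-locked E enolate gives the anti aldol (C6 S), the aldehyde adds to the enolate face syn to the C1 methyl and away from the larger allyl arm (C5 S), and the weakly basic boron enolate does not enolise the β,γ-unsaturated aldehyde.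

Step 5
Reactants: 12 (2S,3R)-2-[(1S)-1-hydroxy-3-methylbut-3-en-1-yl]-3-methyl-3-(prop-2-en-1-yl)cyclopentan-1-one; 13 isopropylmagnesium chloride
Product: 14 (1R,2S,3R)-2-[(1S)-1-hydroxy-3-methylbut-3-en-1-yl]-3-methyl-1-(propan-2-yl)-3-(prop-2-en-1-yl)cyclopentan-1-ol
Conditions: 13 (4 equiv), CeCl3 (4 equiv), THF, −78 → −40 °C; aq. NH4Cl
Reagents that add atoms: isopropylmagnesium chloride (13), CC(C)[Mg]Cl
Why: Organocerium 1,2-addition (Imamoto conditions) outruns enolisation, β-hydride reduction and retro-aldol cleavage; the nucleophile enters the ketone face opposite to the adjacent C5 side chain, which places the new hydroxyl cis to that chain and sets C4 as R.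

Step 6
Reactants: 14 (1R,2S,3R)-2-[(1S)-1-hydroxy-3-methylbut-3-en-1-yl]-3-methyl-1-(propan-2-yl)-3-(prop-2-en-1-yl)cyclopentan-1-ol
Product: 15 jaeschkeanadiol [(1R,4R,5S,6S)-dauc-8-ene-4,6-diol]
Conditions: second-generation Grubbs catalyst (C46H65Cl2N2PRu, 5 mol %), CH2Cl2 (5 mM), 40 °C
Reagents that add atoms: none
Why: Ring-closing metathesis of the allyl and 2-methylallyl arms (trans on the cyclopentane) releases ethylene and closes the trans-fused seven-membered ring with the trisubstituted C8=C9 alkene; no stereocentre is touched.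

Step 7
Reactants: 15 jaeschkeanadiol; 16 4-acetoxybenzoyl chloride
Product: 17 O-acetylferutinin [(1R,4R,5S,6S)-4-hydroxydauc-8-en-6-yl 4-acetoxybenzoate]
Conditions: 16 (1.5 equiv), Et3N (3 equiv), DMAP (20 mol %), CH2Cl2, 0 → 25 °C
Reagents that add atoms: 4-acetoxybenzoyl chloride (16), CC(=O)Oc1ccc(cc1)C(Cl)=O
Why: DMAP-catalysed acylation (nucleophilic catalysis): only the secondary C6 hydroxyl reacts, the tertiary C4 hydroxyl is inert, and C6 keeps its configuration because the alcohol C–O bond is not broken.

Step 8
Reactants: 17 O-acetylferutinin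
Product: 19 ferugin [(1R,4R,5S,6S,9S)-4,9-dihydroxydauc-8(14)-en-6-yl 4-hydroxybenzoate], via O-acetylferugin 18 (not isolated)
Conditions: 9-mesityl-3,6-di-tert-butyl-10-phenylacridinium tetrafluoroborate (5 mol %), Co(dmgH)2pyCl (5 mol %), H2O (20 equiv), MeCN (0.05 M), 450 nm LEDs, 25 °C, Ar, 24 h; then pyrrolidine (5 equiv), 25 °C, 1 h
Reagents that add atoms: water, O
Why: Proposed new method: acceptorless dehydrogenative anti-Markovnikov hydroxylation of an unactivated trisubstituted alkene with water (a formal "water-ene" reaction) — the excited acridinium (about +2.0 V vs SCE) oxidises only the C8=C9 alkene to its radical cation (the acetoxybenzoate and the 1,1-disubstituted alkene of the product lie above about +2.3 V, so the reaction stops after one oxidation), water adds at the less substituted C9 from the α-face (anti to the angular C1 methyl that screens the β-face) to leave the tertiary C8 radical and set C9 as S, divalent cobalt formed from Co(dmgH)2pyCl then removes the most accessible β-hydrogen (the C14 methyl, Hofmann sense; C7–H is shielded by the C6 ester) to give the exocyclic alkene, and the trivalent cobalt hydride plus the released proton give H2 while the acridine radical returns cobalt to the divalent state; the closest known reaction types are acridinium-photocatalysed anti-Markovnikov hydrofunctionalisation of alkenes and acridinium/cobaloxime dehydrogenative alkene functionalisation (anti-Markovnikov Wacker-type oxidation of styrenes, dehydrogenative allylic amination), neither shown to give allylic alcohols from aliphatic alkenes and water; the second stage is a routine chemoselective aminolysis of the aryl acetate that leaves the hindered C6 benzoate untouched.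

**Compound list**

1 | 3-ethoxycyclopent-2-en-1-one | CCOC1=CC(=O)CC1 | starting material
2 | allylmagnesium bromide | C=CC[Mg]Br | starting material
3 | bromomagnesium 3-ethoxy-1-(prop-2-en-1-yl)cyclopent-2-en-1-olate (racemic) | CCOC1=CC(CC=C)(O[Mg]Br)CC1 | intermediate (not isolated)
4 | 3-(prop-2-en-1-yl)cyclopent-2-en-1-one | C=CCC1=CC(=O)CC1 | intermediate
5 | trimethylaluminium | C[Al](C)C | starting material
6 | dimethylaluminium (3R)-3-methyl-3-(prop-2-en-1-yl)cyclopent-1-en-1-olate | C[Al](C)OC1=C[C@](C)(CC1)CC=C | intermediate (not isolated)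
7 | triethyl{[(3R)-3-methyl-3-(prop-2-en-1-yl)cyclopent-1-en-1-yl]oxy}silane | CC[Si](CC)(CC)OC1=C[C@](C)(CC1)CC=C | intermediate
8 | 3-methylbut-3-en-1-ol | C=C(C)CCO | starting material
9 | 3-methylbut-3-enal | C=C(C)CC=O | intermediate
10 | lithium (3R)-3-methyl-3-(prop-2-en-1-yl)cyclopent-1-en-1-olate | [Li]OC1=C[C@](C)(CC1)CC=C | intermediate (not isolated)
11 | dicyclohexyl{[(3R)-3-methyl-3-(prop-2-en-1-yl)cyclopent-1-en-1-yl]oxy}borane | C1CCCCC1B(OC2=C[C@](C)(CC2)CC=C)C3CCCCC3 | intermediate (not isolated)
12 | (2S,3R)-2-[(1S)-1-hydroxy-3-methylbut-3-en-1-yl]-3-methyl-3-(prop-2-en-1-yl)cyclopentan-1-one; side chain cis to the ring methyl, trans to allyl | C=C(C)C[C@H](O)[C@@H]1[C@](C)(CCC1=O)CC=C | intermediate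
13 | isopropylmagnesium chloride | CC(C)[Mg]Cl | starting material
14 | (1R,2S,3R)-2-[(1S)-1-hydroxy-3-methylbut-3-en-1-yl]-3-methyl-1-(propan-2-yl)-3-(prop-2-en-1-yl)cyclopentan-1-ol; tertiary OH cis to the side chain and to the ring methyl | C=C(C)C[C@H](O)[C@@H]1[C@](C)(CC[C@@]1(O)C(C)C)CC=C | intermediate
15 | jaeschkeanadiol, (1R,4R,5S,6S)-dauc-8-ene-4,6-diol (trans-fused; 1β-Me, 4β-OH, 5α-H, 6α-OH) | CC=1C[C@H](O)[C@@H]2[C@](C)(CC[C@@]2(O)C(C)C)CC1 | intermediate
16 | 4-acetoxybenzoyl chloride | CC(=O)Oc1ccc(cc1)C(Cl)=O | starting material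
17 | O-acetylferutinin, (1R,4R,5S,6S)-4-hydroxydauc-8-en-6-yl 4-acetoxybenzoate | CC=1C[C@H](OC(=O)c2ccc(OC(C)=O)cc2)[C@@H]2[C@](C)(CC[C@@]2(O)C(C)C)CC1 | intermediate
18 | O-acetylferugin, (1R,4R,5S,6S,9S)-4,9-dihydroxydauc-8(14)-en-6-yl 4-acetoxybenzoate | C=C1C[C@H](OC(=O)c2ccc(OC(C)=O)cc2)[C@@H]2[C@](C)(CC[C@@]2(O)C(C)C)C[C@@H]1O | intermediate (not isolated)
19 | ferugin, (1R,4R,5S,6S,9S)-4,9-dihydroxydauc-8(14)-en-6-yl 4-hydroxybenzoate | C=C1C[C@H](OC(=O)c2ccc(O)cc2)[C@@H]2[C@](C)(CC[C@@]2(O)C(C)C)C[C@@H]1O | target

**Step count and risks**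

Total step count: 8 (steps 1–8; step 3 is a one-step side branch).
Longest linear sequence: 7 steps (1, 2, 4, 5, 6, 7, 8, from compound 1).
The enantiomeric purity fixed in step 2 is carried through. Diol 15 is the point at which recrystallisation would be attempted if enrichment is needed, and the minor C5 diastereomer from step 4 is removed by chromatography at 12 or 14.

The three steps most likely to fail:

Step 8 (the new reaction). Risks are allylic deprotonation of the radical cation instead of water addition, loss of the C9 hydrogen to give the enol and then the C9 ketone, and incomplete α-face selectivity. The fallback uses known chemistry and sets out from 17. A Schenck ene reaction with singlet oxygen (O2, 5,10,15,20-tetraphenylporphyrin 1 mol %, CH2Cl2, 0 °C, visible light) gives a mixture of allylic hydroperoxides that includes (1R,4R,5S,6S,9S)-9-hydroperoxy-4-hydroxydauc-8(14)-en-6-yl 4-acetoxybenzoate F1, formed by attack on the α-face at C9 with hydrogen abstraction from C14. Reduction in the same flask with PPh3 and chromatography to remove the regioisomeric allylic alcohols gives 18, where the fallback comes back to the route; 18 is deacetylated with pyrrolidine as in the second stage of step 8 to give 19.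

Step 4 (aldol). Risks are enolisation or conjugation of the β,γ-unsaturated aldehyde, modest facial discrimination between methyl and allyl at the neighbouring quaternary carbon, and incomplete anti selectivity. The fallback sets out from 7 and removes the sensitive aldehyde and the aldol control of C6.
- Lewis-acid-catalysed aqueous hydroxymethylation (37% aq. HCHO, Yb(OTf)3 10 mol %, THF/H2O, 25 °C) gives (2S,3R)-2-(hydroxymethyl)-3-methyl-3-(prop-2-en-1-yl)cyclopentan-1-one F2.
- Addition of i-PrMgCl/CeCl3 (THF, −78 °C) gives (1R,2S,3R)-2-(hydroxymethyl)-3-methyl-1-(propan-2-yl)-3-(prop-2-en-1-yl)cyclopentan-1-ol F3.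
- Selective oxidation of the primary alcohol (TEMPO 10 mol %, PhI(OAc)2, CH2Cl2) gives (1R,2R,5R)-2-hydroxy-5-methyl-2-(propan-2-yl)-5-(prop-2-en-1-yl)cyclopentane-1-carbaldehyde F4.
- Chelation-controlled Barbier methallylation (3-bromo-2-methylprop-1-ene, In powder, THF/H2O) adds to the aldehyde face away from the quaternary carbon of the hydroxyl–aldehyde chelate and gives the 1,3-anti diol 14.

The fallback comes back to the route at 14, so it also replaces step 5.

Step 5 (isopropyl addition). Risks are retro-aldol cleavage of the aldolate, enolisation, and β-hydride reduction of the hindered ketone by the branched reagent. The fallback sets out from 12 and reverses the order of ring closure and addition, using an sp2 nucleophile that cannot transfer hydride.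
- Ring-closing metathesis of 12 (second-generation Grubbs catalyst 5 mol %, CH2Cl2, 40 °C) gives (3aR,8S,8aS)-8-hydroxy-3a,6-dimethyl-3,3a,4,7,8,8a-hexahydroazulen-1(2H)-one F5.
- Isopropenylmagnesium bromide/CeCl3 (THF, −78 °C) adds to the α-face, anti to C6, and gives (1R,4S,5S,6S)-dauca-8,11-diene-4,6-diol F6.
- RhCl(PPh3)3 (5 mol %) under H2 (1 atm, benzene/EtOH) hydrogenates only the 1,1-disubstituted isopropenyl alkene and leaves the trisubstituted ring alkene.

The fallback comes back to the route at 15, so it also replaces step 6.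

**Further compounds**

F1 | step 8 | (1R,4R,5S,6S,9S)-9-hydroperoxy-4-hydroxydauc-8(14)-en-6-yl 4-acetoxybenzoate | C=C1C[C@H](OC(=O)c2ccc(OC(C)=O)cc2)[C@@H]2[C@](C)(CC[C@@]2(O)C(C)C)C[C@@H]1OO
F2 | step 4 | (2S,3R)-2-(hydroxymethyl)-3-methyl-3-(prop-2-en-1-yl)cyclopentan-1-one | OC[C@@H]1[C@](C)(CCC1=O)CC=C
F3 | step 4 | (1R,2S,3R)-2-(hydroxymethyl)-3-methyl-1-(propan-2-yl)-3-(prop-2-en-1-yl)cyclopentan-1-ol | OC[C@@H]1[C@](C)(CC[C@@]1(O)C(C)C)CC=C
F4 | step 4 | (1R,2R,5R)-2-hydroxy-5-methyl-2-(propan-2-yl)-5-(prop-2-en-1-yl)cyclopentane-1-carbaldehyde | O=C[C@@H]1[C@](C)(CC[C@@]1(O)C(C)C)CC=C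
F5 | step 5 | (3aR,8S,8aS)-8-hydroxy-3a,6-dimethyl-3,3a,4,7,8,8a-hexahydroazulen-1(2H)-one | CC=1C[C@H](O)[C@@H]2[C@](C)(CCC2=O)CC1
F6 | step 5 | (1R,4S,5S,6S)-dauca-8,11-diene-4,6-diol | CC=1C[C@H](O)[C@@H]2[C@](C)(CC[C@@]2(O)C(C)=C)CC1
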